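The six-membered carbocycle (C3a, C4, C5, C6, C7, C7a) hides a 2-methoxy enone, C4=C5(OMe)–C6=O, so C5 can be inserted last. A trans lactone, made by catalytic anti-crotylation, is alkylated twice to set the quaternary C3a (allyl anti to the C3 methyl) and is closed to a cyclopenta[b]furanone that lacks C5. Its silyloxy cyclopentadiene takes up chloro(methoxy)carbene; opening of the cyclopropane enlarges the five-membered ring to the 3a-allyl methoxy dienone in one operation. A suprafacial Cope shift then moves allyl from C3a to C5, so C3 relays its configuration through C3a to the remote C5.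

Key step: step 9

Remark: atom labels (O1, C2, C3, C3a, C4 to C7, C7a) follow the benzofuran numbering of the target throughout; (R)-SEGPHOS is assumed to give the (1R,2R) alcohol in step 1, otherwise its antipode is used.

Step 1
Reactants: 1 3,4-dimethoxybenzaldehyde; 2 but-3-en-2-yl acetate (racemic)
Product: 3 (1R,2R)-1-(3,4-dimethoxyphenyl)-2-methylbut-3-en-1-ol
Conditions: [Ir(cod)Cl]2 (cat.), (R)-SEGPHOS, 4-cyano-3-nitrobenzoic acid, Cs2CO3 (cat.), i-PrOH, THF, 90 °C
Reagents that add atoms: none
Why: Iridium-catalysed transfer-hydrogenative carbonyl crotylation (Krische type), in which the (E)-σ-crotyliridium species adds through a closed chair transition state to give the anti adduct and the cyclometallated SEGPHOS complex chooses the aldehyde face, so both stereocentres (later C2 and C3) are set by the catalyst.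

Step 2
Reactants: 3 (1R,2R)-1-(3,4-dimethoxyphenyl)-2-methylbut-3-en-1-ol
Product: 4 (1R,2R)-1-(3,4-dimethoxyphenyl)-2-methylbutane-1,4-diol
Conditions: BH3·THF, THF, 0 °C to rt; then NaOH, H2O2
Reagents that add atoms: hydrogen peroxide, OO
Why: Anti-Markovnikov hydroboration of the monosubstituted alkene and oxidation with retention leave both stereocentres untouched.

Step 3
Reactants: 4 (1R,2R)-1-(3,4-dimethoxyphenyl)-2-methylbutane-1,4-diol
Product: 5 (4R,5R)-5-(3,4-dimethoxyphenyl)-4-methyloxolan-2-one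
Conditions: TEMPO (cat.), PhI(OAc)2, CH2Cl2, rt
Reagents that add atoms: none
Why: TEMPO-mediated oxidation takes the primary alcohol to the aldehyde, whose lactol with the benzylic hydroxyl is oxidised on to the γ-lactone, so the anti diol becomes the trans-4,5-disubstituted lactone.

Step 4
Reactants: 6 2-methoxyprop-1-ene
Product: 7 3-bromo-2-methoxyprop-1-ene
Conditions: NBS, K2CO3 (cat.), PhCF3, 0 °C to rt
Reagents that add atoms: N-bromosuccinimide, O=C1CCC(=O)N1Br
Why: Electrophilic bromination of the enol ether and loss of a methyl proton from the oxocarbenium ion give the allylic bromide (NBS allylic bromination), a masked acetonyl electrophile.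

Step 5
Reactants: 5 (4R,5R)-5-(3,4-dimethoxyphenyl)-4-methyloxolan-2-one; 7 3-bromo-2-methoxyprop-1-ene
Product: 8 (3R,4R,5R)-5-(3,4-dimethoxyphenyl)-3-(2-methoxyprop-2-en-1-yl)-4-methyloxolan-2-one
Conditions: LiN(iPr)2, THF, −78 °C; then 7, −78 to −40 °C; pH 7 work-up
Reagents that add atoms: none
Why: Lactone enolate alkylation (SN2) with the reactive allylic bromide takes place anti to the adjacent C4 methyl group, and this centre is made planar again in step 6.

Step 6
Reactants: 8 (3R,4R,5R)-5-(3,4-dimethoxyphenyl)-3-(2-methoxyprop-2-en-1-yl)-4-methyloxolan-2-one; 9 3-bromoprop-1-ene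
Product: 11 (3S,4R,5R)-5-(3,4-dimethoxyphenyl)-4-methyl-3-(2-oxopropyl)-3-(prop-2-en-1-yl)oxolan-2-one, via enol ether lactone 10 (not isolated)
Conditions: LiN(iPr)2, THF/DMPU, −78 °C; 9; then 1 M HCl, THF, rt
Reagents that add atoms: water, O
Why: Second enolate alkylation, in which the planar trisubstituted enolate takes allyl bromide on the face anti to the adjacent methyl group and so fixes the quaternary centre (later C3a) with allyl trans to methyl, followed by hydrolysis of the enol ether to the methyl ketone on acidic work-up.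

Step 7
Reactants: 11 (3S,4R,5R)-5-(3,4-dimethoxyphenyl)-4-methyl-3-(2-oxopropyl)-3-(prop-2-en-1-yl)oxolan-2-one
Product: 13 (2R,3R,3aS)-2-(3,4-dimethoxyphenyl)-3-methyl-3a-(prop-2-en-1-yl)-2,3,3a,4-tetrahydro-5H-cyclopenta[b]furan-5-one, via hydroxy dione 12 (not isolated)
Conditions: LiN(SiMe3)2, THF, −78 to 0 °C; aq. NH4Cl; then PPTS, 4 Å MS, PhMe, 50 °C
Reagents that add atoms: none
Why: Intramolecular Claisen condensation of the kinetic methyl-ketone enolate on the lactone carbonyl (5-exo-trig, the classical γ-keto ester to cyclopentane-1,3-dione closure) is followed by acid-catalysed vinylogous esterification of the freed benzylic hydroxyl at the only carbonyl it can reach in a fused five-membered ring, with no bond to a stereocentre broken.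

Step 8
Reactants: 13 (2R,3R,3aS)-2-(3,4-dimethoxyphenyl)-3-methyl-3a-(prop-2-en-1-yl)-2,3,3a,4-tetrahydro-5H-cyclopenta[b]furan-5-one
Product: 14 tert-butyl{[(2R,3R,3aR)-2-(3,4-dimethoxyphenyl)-3-methyl-3a-(prop-2-en-1-yl)-3,3a-dihydro-2H-cyclopenta[b]furan-5-yl]oxy}dimethylsilane
Conditions: LiN(iPr)2, THF, −78 °C; tBuMe2SiCl, DMPU
Reagents that add atoms: tert-butyl(chloro)dimethylsilane, CC(C)(C)[Si](C)(C)Cl
Why: Kinetic deprotonation of the vinylogous ester at its only enolisable position (C4) and O-silylation give the cross-conjugated silyloxy cyclopentadiene, which cannot undergo hydrogen shifts because C3a is quaternary.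

Step 9
Reactants: 14 tert-butyl{[(2R,3R,3aR)-2-(3,4-dimethoxyphenyl)-3-methyl-3a-(prop-2-en-1-yl)-3,3a-dihydro-2H-cyclopenta[b]furan-5-yl]oxy}dimethylsilane; 15 dichloro(methoxy)methane
Product: 17 (2R,3R,3aR)-2-(3,4-dimethoxyphenyl)-5-methoxy-3-methyl-3a-(prop-2-en-1-yl)-3,3a-dihydro-1-benzofuran-6(2H)-one, via chloromethoxycyclopropane 16 (not isolated)
Conditions: KOtBu, pentane/THF, −40 °C to rt
Reagents that add atoms: none
Why: Proposed new method: chloro(methoxy)carbene, released from Cl2CHOMe by α-elimination, adds in a concerted [2+1] cheletropic step to the silyl enol ether double bond C4=C6 of the 1-alkoxy-3-silyloxy diene and so closes the cyclopropane 16. Methoxy-assisted loss of chloride and disrotatory two-electron electrocyclic opening of the cyclopropyl cation break the C4–C6 bond, so the five-membered carbocycle (C3a, C4, C6, C7, C7a) is enlarged by C5 to the six-membered ring, and chloride strips the silyl group from the silyloxy pentadienyl cation to leave the 5-methoxy 2,5-dienone. The closest known reaction types are the dihalocarbene ring enlargements of silyl enol ethers to 2-halo enones and of cyclopentadienes or indenes to halo arenes, and the cyclopropanation of electron-rich alkenes by alkoxyhalocarbenes; their union on a silyloxy cyclopentadiene is untested. No lasting stereocentre is created: the cyclopropane centres vanish on opening, C5 ends trigonal, and C2, C3 and C3a are not touched. The step needs site selectivity for C4=C6 over C7=C7a and over the allyl group: C4 is the terminus of the donor diene with the largest HOMO coefficient and attack there is supported by both the silyloxy and the ring oxygen, while the ambiphilic carbene reacts only slowly with a monoalkyl ethylene. The direction of opening is fixed because only cleavage of the bond between the two former alkene carbons gives a cation stabilised by OMe, OSi and O1, and the quaternary C3a blocks aromatisation.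

Step 10
Reactants: 17 (2R,3R,3aR)-2-(3,4-dimethoxyphenyl)-5-methoxy-3-methyl-3a-(prop-2-en-1-yl)-3,3a-dihydro-1-benzofuran-6(2H)-one
Product: 18 (2R,3R,5S)-2-(3,4-dimethoxyphenyl)-5-methoxy-3-methyl-5-(prop-2-en-1-yl)-2,3-dihydro-1-benzofuran-6(5H)-one
Conditions: PhMe, 110 °C (sealed tube)
Reagents that add atoms: none
Why: Thermal [3,3]-sigmatropic (Cope) shift of the allyl group from C3a to C5 across one ring face transfers the C3a configuration to the new quaternary centre C5 (allyl cis to the C2 aryl, trans to the C3 methyl) and gives the conjugated 2,4-dienone, the captodative terminus C5 being preferred over C7, where a shift would end in an aromatic phenol.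

Compound list
1 | 3,4-dimethoxybenzaldehyde | COc1ccc(C=O)cc1OC | starting material
2 | but-3-en-2-yl acetate (racemic) | CC(=O)OC(C)C=C | starting material
3 | (1R,2R)-1-(3,4-dimethoxyphenyl)-2-methylbut-3-en-1-ol | C=C[C@@H](C)[C@H](c1ccc(OC)c(OC)c1)O | intermediate
4 | (1R,2R)-1-(3,4-dimethoxyphenyl)-2-methylbutane-1,4-diol | OCC[C@@H](C)[C@H](c1ccc(OC)c(OC)c1)O | intermediate
5 | (4R,5R)-5-(3,4-dimethoxyphenyl)-4-methyloxolan-2-one | O=C1C[C@@H](C)[C@H](c2ccc(OC)c(OC)c2)O1 | intermediate
6 | 2-methoxyprop-1-ene | C=C(C)OC | starting material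
7 | 3-bromo-2-methoxyprop-1-ene | C=C(CBr)OC | intermediate
8 | (3R,4R,5R)-5-(3,4-dimethoxyphenyl)-3-(2-methoxyprop-2-en-1-yl)-4-methyloxolan-2-one | O=C1[C@H](CC(=C)OC)[C@@H](C)[C@H](c2ccc(OC)c(OC)c2)O1 | intermediate
9 | 3-bromoprop-1-ene (allyl bromide) | C=CCBr | starting material
10 | (3S,4R,5R)-5-(3,4-dimethoxyphenyl)-3-(2-methoxyprop-2-en-1-yl)-4-methyl-3-(prop-2-en-1-yl)oxolan-2-one (not isolated) | O=C1[C@@](CC=C)(CC(=C)OC)[C@@H](C)[C@H](c2ccc(OC)c(OC)c2)O1 | intermediate
11 | (3S,4R,5R)-5-(3,4-dimethoxyphenyl)-4-methyl-3-(2-oxopropyl)-3-(prop-2-en-1-yl)oxolan-2-one | O=C1[C@@](CC=C)(CC(C)=O)[C@@H](C)[C@H](c2ccc(OC)c(OC)c2)O1 | intermediate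
12 | (4S)-4-[(1R,2R)-1-(3,4-dimethoxyphenyl)-1-hydroxypropan-2-yl]-4-(prop-2-en-1-yl)cyclopentane-1,3-dione (not isolated) | C=CC[C@]1(CC(=O)CC1=O)[C@@H](C)[C@@H](O)c1ccc(OC)c(OC)c1 | intermediate
13 | (2R,3R,3aS)-2-(3,4-dimethoxyphenyl)-3-methyl-3a-(prop-2-en-1-yl)-2,3,3a,4-tetrahydro-5H-cyclopenta[b]furan-5-one | C=CC[C@@]12CC(=O)C=C1O[C@@H](c1ccc(OC)c(OC)c1)[C@@H]2C | intermediate
14 | tert-butyl{[(2R,3R,3aR)-2-(3,4-dimethoxyphenyl)-3-methyl-3a-(prop-2-en-1-yl)-3,3a-dihydro-2H-cyclopenta[b]furan-5-yl]oxy}dimethylsilane | C=CC[C@@]12C=C(O[Si](C)(C)C(C)(C)C)C=C1O[C@@H](c1ccc(OC)c(OC)c1)[C@@H]2C | intermediate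
15 | dichloro(methoxy)methane | COC(Cl)Cl | starting material
16 | chloro(methoxy)carbene adduct of 14 across C4=C6, a 6-chloro-6-methoxy-1-silyloxybicyclo[3.1.0]hex-2-ene fused to the dihydrofuran (not isolated; the three cyclopropane centres are not assigned) | C=CC[C@@]12C3C(Cl)(OC)C3(O[Si](C)(C)C(C)(C)C)C=C1O[C@@H](c1ccc(OC)c(OC)c1)[C@@H]2C | intermediate
17 | (2R,3R,3aR)-2-(3,4-dimethoxyphenyl)-5-methoxy-3-methyl-3a-(prop-2-en-1-yl)-3,3a-dihydro-1-benzofuran-6(2H)-one | C=CC[C@@]12C=C(OC)C(=O)C=C1O[C@@H](c1ccc(OC)c(OC)c1)[C@@H]2C | intermediate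
18 | (2R,3R,5S)-2-(3,4-dimethoxyphenyl)-5-methoxy-3-methyl-5-(prop-2-en-1-yl)-2,3-dihydro-1-benzofuran-6(5H)-one | C=CC[C@]1(OC)C=C2C(=CC1=O)O[C@@H](c1ccc(OC)c(OC)c1)[C@@H]2C | target

Total step count: 10. Longest linear sequence: 9 steps (steps 1, 2, 3, 5, 6, 7, 8, 9, 10).

Steps most likely to fail

Step 9 (Proposed new method). The alkoxyhalocarbene may be intercepted by tert-butoxide, may add too slowly to the hindered diene, or the cyclopropane may not ionise cleanly. The fallback uses known chemistry and sets out from 14. Dibromocarbene (CHBr3, KOtBu, pentane, −20 °C to rt) is added to the silyl enol ether double bond to give the dibromocyclopropane adduct of 14 F1. On warming, F1 opens in the established dihalocarbene ring enlargement of silyl enol ethers to (2R,3R,3aR)-5-bromo-2-(3,4-dimethoxyphenyl)-3-methyl-3a-(prop-2-en-1-yl)-3,3a-dihydro-1-benzofuran-6(2H)-one F2. The vinylic bromide is then exchanged for methoxide by copper-catalysed C–O coupling (CuI, 3,4,7,8-tetramethyl-1,10-phenanthroline, Cs2CO3, MeOH, PhMe, 80 °C), and the route is rejoined at 17.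

Step 6. O-allylation, proton transfer between enolate and product, and erosion of facial selectivity at the crowded lithium enolate may lower yield and diastereomer purity at the centre that carries the whole stereochemical relay. The fallback sets out from 8. LiN(iPr)2 and Me3SiCl give the ketene silyl acetal {[(4R,5R)-5-(3,4-dimethoxyphenyl)-3-(2-methoxyprop-2-en-1-yl)-4-methyl-4,5-dihydrofuran-2-yl]oxy}trimethylsilane F3. F3 is allylated under neutral conditions with allyl methyl carbonate and Pd2(dba)3/dppe in THF (Tsuji allylation of ketene silyl acetals, with outer-sphere attack of the π-allyl cation anti to the C4 methyl). This gives 10, and the same acidic work-up rejoins the route at 11.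

Step 4. The labile bromide 7 may form together with its vinylic isomer and may decompose before use. The fallback sets out from 5 and builds the acetonyl arm from an allyl group. Alkylation with 9 (LiN(iPr)2, THF, −78 °C) gives (3R,4R,5R)-5-(3,4-dimethoxyphenyl)-4-methyl-3-(prop-2-en-1-yl)oxolan-2-one F4. Tsuji–Wacker oxidation (PdCl2, CuCl, O2, DMF/H2O) gives (3R,4R,5R)-5-(3,4-dimethoxyphenyl)-4-methyl-3-(2-oxopropyl)oxolan-2-one F5. Ketalisation (HC(OMe)3, MeOH, TsOH) gives (3R,4R,5R)-3-(2,2-dimethoxypropyl)-5-(3,4-dimethoxyphenyl)-4-methyloxolan-2-one F6. Allylation of F6 as in step 6 gives (3S,4R,5R)-3-(2,2-dimethoxypropyl)-5-(3,4-dimethoxyphenyl)-4-methyl-3-(prop-2-en-1-yl)oxolan-2-one F7, and its acidic work-up rejoins the route at 11.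

Further compounds
F1 | step 9 | dibromocarbene adduct of 14 across C4=C6, a 6,6-dibromo-1-silyloxybicyclo[3.1.0]hex-2-ene fused to the dihydrofuran (not isolated; cyclopropane centres not assigned) | C=CC[C@@]12C3C(Br)(Br)C3(O[Si](C)(C)C(C)(C)C)C=C1O[C@@H](c1ccc(OC)c(OC)c1)[C@@H]2C
F2 | step 9 | (2R,3R,3aR)-5-bromo-2-(3,4-dimethoxyphenyl)-3-methyl-3a-(prop-2-en-1-yl)-3,3a-dihydro-1-benzofuran-6(2H)-one | C=CC[C@@]12C=C(Br)C(=O)C=C1O[C@@H](c1ccc(OC)c(OC)c1)[C@@H]2C
F3 | step 6 | {[(4R,5R)-5-(3,4-dimethoxyphenyl)-3-(2-methoxyprop-2-en-1-yl)-4-methyl-4,5-dihydrofuran-2-yl]oxy}trimethylsilane | C[Si](C)(C)OC1=C(CC(=C)OC)[C@@H](C)[C@H](c2ccc(OC)c(OC)c2)O1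
F4 | step 4 | (3R,4R,5R)-5-(3,4-dimethoxyphenyl)-4-methyl-3-(prop-2-en-1-yl)oxolan-2-one | O=C1[C@H](CC=C)[C@@H](C)[C@H](c2ccc(OC)c(OC)c2)O1
F5 | step 4 | (3R,4R,5R)-5-(3,4-dimethoxyphenyl)-4-methyl-3-(2-oxopropyl)oxolan-2-one | O=C1[C@H](CC(C)=O)[C@@H](C)[C@H](c2ccc(OC)c(OC)c2)O1
F6 | step 4 | (3R,4R,5R)-3-(2,2-dimethoxypropyl)-5-(3,4-dimethoxyphenyl)-4-methyloxolan-2-one | O=C1[C@H](CC(C)(OC)OC)[C@@H](C)[C@H](c2ccc(OC)c(OC)c2)O1
F7 | step 4 | (3S,4R,5R)-3-(2,2-dimethoxypropyl)-5-(3,4-dimethoxyphenyl)-4-methyl-3-(prop-2-en-1-yl)oxolan-2-one | O=C1[C@@](CC=C)(CC(C)(OC)OC)[C@@H](C)[C@H](c2ccc(OC)c(OC)c2)O1
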